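The synthesis rests on forming the C8–C9 bond as the last skeletal bond. C8, a tertiary allylic carbinol, is flanked by the cis C9=C10 double bond attached to the quaternary ring-fusion carbon C1 and by the C7 methylene adjoining the C6 carbinol. An intramolecular Nozaki–Hiyama–Kishi addition of a Z-vinyl iodide to a methyl ketone therefore closes the seven-membered ring B, installs the cis alkene and creates the C8 stereocentre in one operation. The precursor is a cyclopentane (ring A) bearing the C1 methyl and Z-2-iodovinyl groups, the C4 isopropyl carbinol and, on C5, a CH(OSiMe2t-Bu)CH2C(O)CH3 chain; O6 is silylated because an O6–Cr–O8 bridge could only give the cis-1,3-diol.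

Key step: step 10

Numbering: daucane locants are used for all intermediates (ring A = C1–C2–C3–C4–C5, ring B = C1–C5–C6–C7–C8–C9–C10); β is the face of the C1 methyl group.
Assumption: in step 2 the enantiomer of the chiral NHC ligand is taken that gives the S-configured quaternary carbon; compound 1 is the purchasable ethylene ketal of ethyl acetoacetate.

Step 1
Reactants: 1 ethyl 2-(2-methyl-1,3-dioxolan-2-yl)acetate
Product: 2 2-(2-methyl-1,3-dioxolan-2-yl)acetaldehyde
Conditions: i-Bu2AlH, CH2Cl2, −78 °C; MeOH, then aq. KNaC4H4O6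
Reagents that add atoms: none
Why: Partial ester reduction by i-Bu2AlH stops at the aldehyde because the tetrahedral aluminium hemiacetal, held by a ketal oxygen, survives at −78 °C until the quench; no stereocentre is formed.

Step 2
Reactants: 3 3-methylcyclopent-2-en-1-one; 4 ethynyltrimethylsilane
Product: 7 (S)-trimethylsilyl enol ether of 3-methyl-3-[1-(trimethylsilyl)ethenyl]cyclopentanone (C4=C5 enol ether), via vinylalane 5 (not isolated), via aluminium enolate 6 (not isolated)
Conditions: 4, i-Bu2AlH, hexanes/THF, 55 °C; then 3, [Ag(NHC)]2 (2.5 mol %; NHC = chiral N-aryl-N′-(2-sulfonatoaryl)imidazolin-2-ylidene), Cu(OTf)2 (5 mol %), THF, −78 °C; then Me3SiOTf, −78 °C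
Reagents that add atoms: trimethylsilyl triflate, C[Si](C)(C)OS(=O)(=O)C(F)(F)F
Why: Copper-catalysed enantioselective conjugate addition of a silicon-substituted vinylalane (from syn hydroalumination of 4, aluminium on the silicon-bearing carbon) to a β-substituted cyclopentenone builds quaternary C1, the chiral NHC–copper complex choosing the enone face (1S), and O-silylation of enolate 6 stores the enolate regiochemistry at C5.

Step 3
Reactants: 7 silyl enol ether; 2 ketal aldehyde
Product: 9 anti aldol (2S,3S)-2-[(1S)-1-hydroxy-2-(2-methyl-1,3-dioxolan-2-yl)ethyl]-3-methyl-3-[1-(trimethylsilyl)ethenyl]cyclopentan-1-one, via lithium enolate 8 (not isolated)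
Conditions: MeLi, THF, 0 °C; then 2, −78 °C; sat. aq. NH4Cl at −78 °C
Reagents that add atoms: none
Why: MeLi cleaves the O–Si bond to the regiodefined lithium enolate, whose aldol addition through a closed chair transition state should set C5 by attack anti to the bulky 1-silylvinyl group (new bond cis to the C1 methyl, which a plain vinyl group could not enforce) and C6 as the anti aldol expected for a ring-locked E-enolate (5S,6S).

Step 4
Reactants: 9 aldol
Product: 10 tert-butyldimethylsilyl ether of 9
Conditions: t-BuMe2SiOTf, 2,6-lutidine, CH2Cl2, −78 °C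
Reagents that add atoms: tert-butyldimethylsilyl triflate, CC(C)(C)[Si](C)(C)OS(=O)(=O)C(F)(F)F
Why: Silyl triflate silylation with a hindered pyridine base protects the secondary aldol hydroxyl at low temperature without retro-aldol, and the ether later keeps O6 out of the ring closure.

Step 5
Reactants: 10 silyloxy ketone
Product: 11 (1R,2S,3S)-2-[(1S)-1-(tert-butyldimethylsilyloxy)-2-(2-methyl-1,3-dioxolan-2-yl)ethyl]-3-methyl-1-(propan-2-yl)-3-[1-(trimethylsilyl)ethenyl]cyclopentan-1-ol
Conditions: i-PrLi, CeCl3, THF, −78 °C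
Reagents that add atoms: isopropyllithium, [Li]C(C)C
Why: Organocerium 1,2-addition (low basicity, high oxophilicity) to the hindered, enolisable cyclopentanone should bring the isopropyl group in anti to the neighbouring C5 side chain, setting C4 with its hydroxyl cis to that chain (4R).

Step 6
Reactants: 11 vinylsilane
Product: 12 1-iodovinyl analogue of 11 (C1 bears C(I)=CH2)
Conditions: N-iodosuccinimide, MeCN, 0 °C → rt, dark
Reagents that add atoms: N-iodosuccinimide, O=C1CCC(=O)N1I
Why: Electrophilic ipso-iododesilylation of the vinylsilane (iodonium attack at the silicon-bearing carbon, β-silyl stabilisation, loss of silicon) exchanges SiMe3 for iodine under neutral conditions that spare ketal, silyl ether and tertiary alcohol.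

Step 7
Reactants: 12 1-iodovinyl compound
Product: 14 iodoalkyne (C1 bears C≡C–I), via dilithium alkoxide acetylide 13 (not isolated)
Conditions: LiN(i-Pr)2 (4 equiv), THF, −78 → 0 °C; then I2, −78 °C
Reagents that add atoms: iodine, II
Why: Anti-periplanar E2 dehydroiodination of the 2-iodoalkene by the lithium amide gives the alkyne (quaternary C1 offers no allylic hydrogen, so no allene can form), and the acetylide made by the excess base is iodinated in the same flask.

Step 8
Reactants: 14 iodoalkyne
Product: 15 Z-vinyl iodide (C1 bears (Z)-CH=CHI)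
Conditions: 2-nitrobenzenesulfonylhydrazide, Et3N, THF/i-PrOH, rt
Reagents that add atoms: none
Why: Diimide reduction (concerted syn transfer of two hydrogens from HN=NH released from the sulfonylhydrazide) turns the iodoalkyne into the Z-iodoalkene and should stop there because the iodoalkene is reduced far more slowly.

Step 9
Reactants: 15 ketal
Product: 16 (1R,2S,3S)-2-[(1S)-1-(tert-butyldimethylsilyloxy)-3-oxobutyl]-3-[(Z)-2-iodoethenyl]-3-methyl-1-(propan-2-yl)cyclopentan-1-ol
Conditions: pyridinium p-toluenesulfonate, acetone/H2O, 50 °C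
Reagents that add atoms: water, O
Why: Acid-catalysed ketal hydrolysis with a pyridinium salt frees the C8 methyl ketone while the hindered secondary silyl ether, the tertiary alcohol and the vinyl iodide persist.

Step 10
Reactants: 16 keto vinyl iodide
Product: 18 (1R,4R,5S,6S,8S)-6-(tert-butyldimethylsilyloxy)dauc-9-ene-4,8-diol, via vinylchromium dichloride 17 (not isolated)
Conditions: CrCl2 (10 equiv), NiCl2 (2 mol %), degassed DMSO, 0.005 M, rt → 45 °C
Reagents that add atoms: none
Why: Divalent chromium turns NiCl2 into zerovalent nickel, which adds oxidatively to the C9–I bond without loss of the Z geometry; exchange of nickel for chromium then gives the trivalent vinylchromium 17, which adds to the C8 carbonyl. The closest known reaction type is the intramolecular Nozaki–Hiyama–Kishi addition, used here with a methyl ketone instead of the usual aldehyde, hence the large excess of CrCl2, high dilution and gentle warming. Ring B closes in the 7-exo-trig mode (C9 attacks trigonal C8, the C=O bond stays outside the ring), and the Z alkene on quaternary C1 together with the preferred C5–C6 rotamer (H6 between C1 and C4) holds C9 close to the ketone. The new stereocentre C8 is controlled by the trans ring fusion, which fixes the forming cycloheptene as a chair with the C1 methyl axial on the β face and the O6 silyl ether equatorial: in the four-centre C9–Cr/C8=O array the carbonyl oxygen is expected to take the pseudo-axial β site at C8, so the ketone methyl lies pseudo-equatorial, clear of the syn-axial C1 methyl, and the 8S carbinol with O8 trans to O6 should result. The step needs carbonyl addition to outrun protonation of the C9–Cr bond and enolisation, and it needs retention of the alkene geometry; the low basicity of vinylchromium, the stereospecific nickel insertion and the O6 silyl ether (no retro-aldol, no O6–Cr–O8 bridge, and an O4–C8 hemiketal disfavoured because the silyl ether would be axial in it) should secure them.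

Step 11
Reactants: 18 silyl ether
Product: 19 (1R,4R,5S,6S,8S)-dauc-9-ene-4,6,8-triol
Conditions: Bu4NF, THF, 0 °C → rt
Reagents that add atoms: none
Why: Fluoride-induced desilylation (Si–F bond formation) frees the C6 hydroxyl under basic conditions that the acid-sensitive tertiary allylic C8 carbinol tolerates.

Step 12
Reactants: 20 vanillic acid
Product: 22 4-(tert-butyldimethylsilyloxy)-3-methoxybenzoic acid, via bis-silyl derivative 21 (not isolated)
Conditions: t-BuMe2SiCl, imidazole, DMF, rt; then AcOH/THF/H2O, rt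
Reagents that add atoms: tert-butyldimethylsilyl chloride, CC(C)(C)[Si](C)(C)Cl
Why: Exhaustive silylation followed by selective hydrolysis of the much more labile silyl ester leaves the acid-stable aryl silyl ether and a free carboxylic acid.

Step 13
Reactants: 19 triol; 22 O-silyl vanillic acid
Product: 24 (1R,4R,5S,6S,8S)-4,8-dihydroxydauc-9-en-6-yl 4-(tert-butyldimethylsilyloxy)-3-methoxybenzoate, via acid chloride 23 (not isolated)
Conditions: 22, (COCl)2, DMF (cat.), CH2Cl2, 0 °C → rt, evaporate; then 19, Et3N, DMAP, CH2Cl2, 0 °C → rt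
Reagents that add atoms: none
Why: Acid chloride formation and DMAP-catalysed acylation (nucleophilic catalysis) esterify only the secondary, equatorial C6 hydroxyl, since the tertiary C4 and C8 hydroxyls are too hindered to react.

Step 14
Reactants: 24 silyl-protected ester
Product: 25 (1R,4R,5S,6S,8S)-4,8-dihydroxydauc-9-en-6-yl 4-hydroxy-3-methoxybenzoate (target)
Conditions: Bu4NF, AcOH, THF, 0 °C
Reagents that add atoms: none
Why: Fluoride cleaves the aryl silyl ether rapidly at 0 °C (desilylation), and the acetic acid buffer keeps the benzoate ester and the tertiary allylic alcohol intact.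

Compound list
1 | ethyl 2-(2-methyl-1,3-dioxolan-2-yl)acetate | CCOC(=O)CC1(C)OCCO1 | starting material
2 | 2-(2-methyl-1,3-dioxolan-2-yl)acetaldehyde | O=CCC1(C)OCCO1 | intermediate
3 | 3-methylcyclopent-2-en-1-one | CC1=CC(=O)CC1 | starting material
4 | ethynyltrimethylsilane | C#C[Si](C)(C)C | starting material
5 | diisobutyl[1-(trimethylsilyl)ethenyl]alane (formed in the flask) | C=C([Si](C)(C)C)[Al](CC(C)C)CC(C)C | intermediate
6 | diisobutylaluminium (S)-3-methyl-3-[1-(trimethylsilyl)ethenyl]cyclopent-1-en-1-olate (formed in the flask) | C1=C(O[Al](CC(C)C)CC(C)C)CC[C@]1(C)C(=C)[Si](C)(C)C | intermediate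
7 | (S)-trimethyl({3-methyl-3-[1-(trimethylsilyl)ethenyl]cyclopent-1-en-1-yl}oxy)silane | C1=C(O[Si](C)(C)C)CC[C@]1(C)C(=C)[Si](C)(C)C | intermediate
8 | lithium (S)-3-methyl-3-[1-(trimethylsilyl)ethenyl]cyclopent-1-en-1-olate (formed in the flask) | C1=C(O[Li])CC[C@]1(C)C(=C)[Si](C)(C)C | intermediate
9 | (2S,3S)-2-[(1S)-1-hydroxy-2-(2-methyl-1,3-dioxolan-2-yl)ethyl]-3-methyl-3-[1-(trimethylsilyl)ethenyl]cyclopentan-1-one (side chain cis to the ring methyl) | CC1(OCCO1)C[C@H](O)[C@H]2C(=O)CC[C@]2(C)C(=C)[Si](C)(C)C | intermediate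
10 | (2S,3S)-2-[(1S)-1-(tert-butyldimethylsilyloxy)-2-(2-methyl-1,3-dioxolan-2-yl)ethyl]-3-methyl-3-[1-(trimethylsilyl)ethenyl]cyclopentan-1-one | CC1(OCCO1)C[C@H](O[Si](C)(C)C(C)(C)C)[C@H]2C(=O)CC[C@]2(C)C(=C)[Si](C)(C)C | intermediate
11 | (1R,2S,3S)-2-[(1S)-1-(tert-butyldimethylsilyloxy)-2-(2-methyl-1,3-dioxolan-2-yl)ethyl]-3-methyl-1-(propan-2-yl)-3-[1-(trimethylsilyl)ethenyl]cyclopentan-1-ol (hydroxyl cis to the side chain) | CC1(OCCO1)C[C@H](O[Si](C)(C)C(C)(C)C)[C@H]2[C@](O)(C(C)C)CC[C@]2(C)C(=C)[Si](C)(C)C | intermediate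
12 | (1R,2S,3S)-2-[(1S)-1-(tert-butyldimethylsilyloxy)-2-(2-methyl-1,3-dioxolan-2-yl)ethyl]-3-(1-iodoethenyl)-3-methyl-1-(propan-2-yl)cyclopentan-1-ol | CC1(OCCO1)C[C@H](O[Si](C)(C)C(C)(C)C)[C@H]2[C@](O)(C(C)C)CC[C@]2(C)C(I)=C | intermediate
13 | dilithium C4-alkoxide C9-acetylide of the terminal alkyne derived from 12 (formed in the flask) | CC1(OCCO1)C[C@H](O[Si](C)(C)C(C)(C)C)[C@H]2[C@](O[Li])(C(C)C)CC[C@]2(C)C#C[Li] | intermediate
14 | (1R,2S,3S)-2-[(1S)-1-(tert-butyldimethylsilyloxy)-2-(2-methyl-1,3-dioxolan-2-yl)ethyl]-3-(iodoethynyl)-3-methyl-1-(propan-2-yl)cyclopentan-1-ol | CC1(OCCO1)C[C@H](O[Si](C)(C)C(C)(C)C)[C@H]2[C@](O)(C(C)C)CC[C@]2(C)C#CI | intermediate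
15 | (1R,2S,3S)-2-[(1S)-1-(tert-butyldimethylsilyloxy)-2-(2-methyl-1,3-dioxolan-2-yl)ethyl]-3-[(Z)-2-iodoethenyl]-3-methyl-1-(propan-2-yl)cyclopentan-1-ol | CC1(OCCO1)C[C@H](O[Si](C)(C)C(C)(C)C)[C@H]2[C@](O)(C(C)C)CC[C@]2(C)/C=C\I | intermediate
16 | (1R,2S,3S)-2-[(1S)-1-(tert-butyldimethylsilyloxy)-3-oxobutyl]-3-[(Z)-2-iodoethenyl]-3-methyl-1-(propan-2-yl)cyclopentan-1-ol (O6-silyl iodo keto diol) | CC(=O)C[C@H](O[Si](C)(C)C(C)(C)C)[C@H]1[C@](O)(C(C)C)CC[C@]1(C)/C=C\I | intermediate
17 | dichloro{(Z)-2-[(1S,2S,3R)-2-[(1S)-1-(tert-butyldimethylsilyloxy)-3-oxobutyl]-3-hydroxy-1-methyl-3-(propan-2-yl)cyclopentyl]ethenyl}chromium (formed in the flask) | CC(=O)C[C@H](O[Si](C)(C)C(C)(C)C)[C@H]1[C@](O)(C(C)C)CC[C@]1(C)/C=C\[Cr](Cl)Cl | intermediate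
18 | (1R,4R,5S,6S,8S)-6-(tert-butyldimethylsilyloxy)dauc-9-ene-4,8-diol (trans-fused; 4-OH β, 6-O α, 8-OH β) | CC(C)(C)[Si](C)(C)O[C@H]1C[C@](C)(O)C=C[C@@]2(C)CC[C@@](O)(C(C)C)[C@H]12 | intermediate
19 | (1R,4R,5S,6S,8S)-dauc-9-ene-4,6,8-triol | O[C@H]1C[C@](C)(O)C=C[C@@]2(C)CC[C@@](O)(C(C)C)[C@H]12 | intermediate
20 | vanillic acid (4-hydroxy-3-methoxybenzoic acid) | COc1cc(C(=O)O)ccc1O | starting material
21 | tert-butyldimethylsilyl 4-(tert-butyldimethylsilyloxy)-3-methoxybenzoate (formed in the flask) | COc1cc(C(=O)O[Si](C)(C)C(C)(C)C)ccc1O[Si](C)(C)C(C)(C)C | intermediate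
22 | 4-(tert-butyldimethylsilyloxy)-3-methoxybenzoic acid | COc1cc(C(=O)O)ccc1O[Si](C)(C)C(C)(C)C | intermediate
23 | 4-(tert-butyldimethylsilyloxy)-3-methoxybenzoyl chloride (formed in the flask) | COc1cc(C(=O)Cl)ccc1O[Si](C)(C)C(C)(C)C | intermediate
24 | (1R,4R,5S,6S,8S)-4,8-dihydroxydauc-9-en-6-yl 4-(tert-butyldimethylsilyloxy)-3-methoxybenzoate | COc1cc(C(=O)O[C@H]2C[C@](C)(O)C=C[C@@]3(C)CC[C@@](O)(C(C)C)[C@H]23)ccc1O[Si](C)(C)C(C)(C)C | intermediate
25 | (1R,4R,5S,6S,8S)-4,8-dihydroxydauc-9-en-6-yl 4-hydroxy-3-methoxybenzoate | COc1cc(C(=O)O[C@H]2C[C@](C)(O)C=C[C@@]3(C)CC[C@@](O)(C(C)C)[C@H]23)ccc1O | target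

Total step count: 14. Longest linear sequence: 12 steps (from 3 or 4 through steps 2–11, 13 and 14; also 12 from 1 through steps 1, 3–11, 13 and 14).

Steps most likely to fail

Step 10 (key step). Addition of the hindered vinylchromium to a ketone may be slow, so that protonation of the C9–Cr bond (loss of iodine without ring closure) or enolisation competes, and the facial selectivity at C8 may be incomplete. The fallback is a Barbier-type anionic cyclisation that sets out from 16. The C4 hydroxyl is capped with 1-(trimethylsilyl)imidazole (CH2Cl2, rt) to give the C4 trimethylsilyl ether of 16 F1. Lithium–iodine exchange with t-BuLi (2.1 equiv, THF/Et2O/pentane, −105 °C) generates the Z-vinyllithium with retention, and it adds at once to the C8 ketone to give the cyclised 4-O-trimethylsilyl 6-O-tert-butyldimethylsilyl dauc-9-ene-4,6,8-triol F2. Bu4NF in THF then removes both silyl groups, and the route is rejoined at 19.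

Step 3. The lithium aldol may show poor anti/syn selectivity at C6, or the hindered aldolate may revert.

Step 5. The secondary organometallic may enolise the hindered ketone or reduce it by β-hydride transfer instead of adding. The fallback sets out from 10 and uses an sp2 nucleophile that is smaller and cannot transfer hydride. CH2=C(CH3)MgBr with CeCl3 (THF, −78 → 0 °C) should add anti to the C5 side chain to give the isopropenyl carbinol F3. Hydroxyl-directed hydrogenation with [Rh(nbd)(dppb)]BF4 under H2 pressure in CH2Cl2 then saturates only the allylic-alcohol alkene, leaving the hindered, undirected vinylsilane, and returns to 11.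

Further compounds
F1 | step 10 | (Z)-iodovinyl methyl ketone 16 with the C4 hydroxyl as trimethylsilyl ether | CC(=O)C[C@H](O[Si](C)(C)C(C)(C)C)[C@H]1[C@](O[Si](C)(C)C)(C(C)C)CC[C@]1(C)/C=C\I
F2 | step 10 | (1R,4R,5S,6S,8S)-6-(tert-butyldimethylsilyloxy)-4-(trimethylsilyloxy)dauc-9-en-8-ol | CC(C)(C)[Si](C)(C)O[C@H]1C[C@](C)(O)C=C[C@@]2(C)CC[C@@](O[Si](C)(C)C)(C(C)C)[C@H]12
F3 | step 5 | isopropenyl analogue of 11 (prop-1-en-2-yl on C4 in place of isopropyl) | CC1(OCCO1)C[C@H](O[Si](C)(C)C(C)(C)C)[C@H]2[C@](O)(C(C)=C)CC[C@]2(C)C(=C)[Si](C)(C)C
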